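3 questions are put to this flask, and each is answered here before any run is shown.

    X + D → 2 D (k1 = 0.0041 M⁻¹ s⁻¹)
    X → D (k2 = 4.8 × 10⁻⁵ s⁻¹)
    X ⇌ L (K3 = 0.43, k3 = 0.0020 s⁻¹)
X 0.40 M; time 80 min
- what has gone from X into another species counts as reacted, even if it can come back
- the reaction counts as stopped when no species that holds the X changes by six tenths of a point or more over the second half of the time
- run time (flask): 80 min
- why nothing more happens at 80 min, or that something still does (forward and back rates have come level / it is still moving / all of X has reacted)
- how much of the X has reacted by 80 min
- how much D there is at 80 min, in percent of the X charged

What does X do first? It passes into L and comes back with a relaxation half-life of 1.74 min, shorter than the run, so this is a fast pre-equilibrium in which cX is 69.9% of the pool cX + cL.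

What starts D? Step 2 does, since step 1 needs D, but step 1 overtakes it once cD passes 0.0117 M, so that concentration works as a seed added to cD.

And the clock? It is the growth time 14.1 min, the inverse of the product of k1, the sum of charge and seed, and the share of X. The ratio of cD plus seed to the pool starts at seed over charge and multiplies by e every growth time, reaching 8.46 by 80.0 min, which puts D at 89.1%.

Does that share last? Not quite: putting the answer back in, the pool near the end of my curve falls, per unit of itself, at 0.0633 min⁻¹, which eats into L's way back of 0.279 min⁻¹, so L lags and the share of X ends near 64.3%. Running that share from 40.0 min onward gives 86.7%.

So I commit to D between 86.7% and 89.1%, and, with L counted as reacted, to a conversion between 91.4% and 93.0%. Has it stopped? My curve stands at 31.3% at 40.0 min, against the 86.7% to 89.1% reckoned for 80.0 min, so it is still moving.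

The forecast gives 88.2% of D, 92.3% reacted and "it is still moving", holding that “X is still being consumed irreversibly”.

The simulation gives 88.2% of D, 92.3% reacted and "it is still moving", and that D, put back into the ratio, reads as a growth time averaged over the run of 14.3 min against 14.1 min. The neighbour charged with 0.10 M of X keeps the seed, but its growth time is 52.0 min, so its ratio reaches 0.545 and the reckoning gives 27.7% of D. That neighbour's run holds 28.0% of D at 80.0 min, with 50.0% still X.

The numbers of this flask were set for the occasion; the result is computed.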